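**Strategy.** Ring C of the target is read as a 2,3-dihydro-4H-pyran-4-one, O1–C2–C3–C4(=O)–C4a=C8a (flavanone numbering), the retron of a formal oxa-Diels–Alder reaction. The disconnection pairs protected protocatechualdehyde (C2=O1) with an oxygenated diene C3=C4–C4a=C8a whose C4a=C8a bond lies in a 5,6-dihydro form of ring A, built from cyclohexane-1,3-dione and geraniol. One catalytic asymmetric Mukaiyama aldol–cyclocondensation then forms C2–C3 and O1–C8a and sets both stereocentres. The precursor is a tris-silylated triene on a geranyloxycyclohexadiene; ring A is aromatized afterwards with DDQ and three silyl groups are removed at the end.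

Key step: step 5

Remarks: flavanone numbering is used for all intermediates (ring A = carbocycle C4a–C8a, ring B = catechol ring, ring C = pyranone; geranyl = (2E)-3,7-dimethylocta-2,6-dien-1-yl). Weinreb amide 4 is assumed to be a catalogue compound.

**Step 1**
Reactants: 1 cyclohexane-1,3-dione; 2 geraniol
Product: 3 3-(geranyloxy)cyclohex-2-en-1-one
Conditions: PPh3, DIAD, THF, 0 °C → rt
Reagents that add atoms: none
Why: Mitsunobu O-alkylation, in which the acidic enol of the 1,3-dione should displace the alkoxyphosphonium of the primary allylic alcohol by SN2 to give the vinylogous ester with the E-alkene untouched, the mixture being kept at or below rt to avoid Claisen rearrangement.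

**Step 2**
Reactants: 3 3-(geranyloxy)cyclohex-2-en-1-one; 4 2-[(tert-butyldimethylsilyl)oxy]-N-methoxy-N-methylacetamide
Product: 5 6-{[(tert-butyldimethylsilyl)oxy]acetyl}-3-(geranyloxy)cyclohex-2-en-1-one (β-diketone, largely enolized, C6 configurationally labile)
Conditions: LDA (1.1 equiv), THF, −78 °C; then 4, −78 → 0 °C; AcOH quench
Reagents that add atoms: none
Why: Claisen-type C-acylation of the kinetic α′-lithium enolate of the vinylogous ester by the Weinreb amide, whose chelated tetrahedral adduct should persist until the quench so that the acidic β-diketone does not consume enolate.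

**Step 3**
Reactants: 5 6-{[(tert-butyldimethylsilyl)oxy]acetyl}-3-(geranyloxy)cyclohex-2-en-1-one
Product: 7 tert-butyl({(1Z)-2-[4-(geranyloxy)-2-(trimethylsilyloxy)cyclohexa-1,3-dien-1-yl]-2-(trimethylsilyloxy)ethenyl}oxy)dimethylsilane, via monosilyl dienol ether 6 (not isolated)
Conditions: TMSCl, Et3N, CH2Cl2, 0 °C → rt, filtered and concentrated under argon; then LDA, TMSCl, THF, −78 °C
Reagents that add atoms: chlorotrimethylsilane (TMSCl), C[Si](C)(C)Cl
Why: Two-stage silyl enol ether formation of the 1,3-bis(silyloxy)diene type, O-silylation of the enolized β-diketone followed by kinetic deprotonation at C3 (the only CH2 directly α to the remaining C4 ketone) and O-silylation, the Z enol ether being expected but of no consequence for the later stereochemistry.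

**Step 4**
Reactants: 8 3,4-dihydroxybenzaldehyde
Product: 9 3,4-bis[(tert-butyldimethylsilyl)oxy]benzaldehyde
Conditions: TBSCl (2.2 equiv), imidazole, DMF, rt
Reagents that add atoms: tert-butyldimethylsilyl chloride (TBSCl), CC(C)(C)[Si](C)(C)Cl
Why: Imidazole-promoted silylation of both phenols, a standard silyl ether protection that leaves the aldehyde free.

**Step 5**
Reactants: 7 bis(trimethylsilyl) triene; 9 3,4-bis[(tert-butyldimethylsilyl)oxy]benzaldehyde
Product: 11 (2R,3R)-2-{3,4-bis[(tert-butyldimethylsilyl)oxy]phenyl}-3-[(tert-butyldimethylsilyl)oxy]-7-(geranyloxy)-2,3,5,6-tetrahydro-4H-chromen-4-one, via aldol silyl ether 10 (not isolated)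
Conditions: Ti(OiPr)4 (10 mol %), (S)-BINOL (20 mol %), 4 Å MS, Et2O, −20 °C; then CF3CO2H, CH2Cl2, −20 → 0 °C
Reagents that add atoms: none
Why: The titanium–BINOL Lewis acid (tetravalent titanium) activates aldehyde 9 and triene 7 attacks through C3 in a Mukaiyama aldol that forms C2–C3 and, after silyl transfer, gives 10; CF3CO2H then lets the C2 oxygen add to C8a and expel the silanol, forming O1–C8a in the same flask. The closest known reaction type is the catalytic asymmetric formal oxa-Diels–Alder reaction (Mukaiyama aldol–cyclocondensation) of 1-alkoxy-3-silyloxy and 1,3-bis(silyloxy) dienes with aryl aldehydes, which gives 2-aryl-2,3-dihydro-4H-pyran-4-ones. Ring C closes by 6-exo-trig attack of the C2 oxygen on the C8a oxocarbenium (silyloxy-substituted carbonyl) carbon, followed by elimination to the vinylogous ester O1–C8a=C4a–C4=O. C2 is controlled by the (S)-BINOL ligand, which by analogy with this catalyst family should direct the nucleophile to the Si face of the aldehyde and so give 2R; C3 is controlled by the open antiperiplanar transition state, expected to favour the anti adduct and hence the 2,3-trans product, and as the carbon α to the C4 ketone it can still equilibrate to the more stable diequatorial trans isomer. The step needs reaction at C3 and not at C8 or C4a, which the terminal, least hindered position of the cross-conjugated silyl polyenol ether (vinylogous to the C8a and C7 oxygens) should secure, and it needs the geranyl dienol ether and the silyl ethers to survive, which the short, cold acid treatment should allow.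

**Step 6**
Reactants: 11 (2R,3R)-tetrahydrochromenone
Product: 12 (2R,3R)-2-{3,4-bis[(tert-butyldimethylsilyl)oxy]phenyl}-3-[(tert-butyldimethylsilyl)oxy]-7-(geranyloxy)-2,3-dihydro-4H-chromen-4-one
Conditions: DDQ (1.1 equiv), toluene, 0 °C → rt
Reagents that add atoms: none
Why: Quinone dehydrogenation, in which DDQ should abstract hydride from C5 of the 1,3-cyclohexadiene to give a cation stabilised by O1 and the C7 oxygen, loss of the C6 proton then giving aromatic ring A; the gain of aromaticity should make this far faster than attack on the geranyl chain or on C2–H, and both stereocentres are untouched.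

**Step 7**
Reactants: 12 tris-silylated flavanonol
Product: 13 (2R,3R)-2-(3,4-dihydroxyphenyl)-7-(geranyloxy)-3-hydroxy-2,3-dihydro-4H-chromen-4-one (target)
Conditions: HF·pyridine, pyridine, THF, 0 °C → rt
Reagents that add atoms: none
Why: Fluoride-mediated desilylation under pyridine-buffered, mildly acidic conditions should cleave the two aryl and the secondary silyl ethers without base-induced epimerization or ring opening of the flavanonol and without touching the aryl geranyl ether or the stereocentres.

**Compound list**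

1 | cyclohexane-1,3-dione | O=C1CCCC(=O)C1 | starting material
2 | geraniol, (2E)-3,7-dimethylocta-2,6-dien-1-ol | CC(C)=CCC/C(C)=C/CO | starting material
3 | 3-(geranyloxy)cyclohex-2-en-1-one | CC(C)=CCC/C(C)=C/COC1=CC(=O)CCC1 | intermediate
4 | 2-[(tert-butyldimethylsilyl)oxy]-N-methoxy-N-methylacetamide | CON(C)C(=O)CO[Si](C)(C)C(C)(C)C | starting material
5 | 6-{[(tert-butyldimethylsilyl)oxy]acetyl}-3-(geranyloxy)cyclohex-2-en-1-one (diketo form drawn) | CC(C)=CCC/C(C)=C/COC1=CC(=O)C(CC1)C(=O)CO[Si](C)(C)C(C)(C)C | intermediate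
6 | 2-[(tert-butyldimethylsilyl)oxy]-1-[4-(geranyloxy)-2-(trimethylsilyloxy)cyclohexa-1,3-dien-1-yl]ethan-1-one | CC(C)=CCC/C(C)=C/COC1=CC(O[Si](C)(C)C)=C(CC1)C(=O)CO[Si](C)(C)C(C)(C)C | intermediate
7 | tert-butyl({(1Z)-2-[4-(geranyloxy)-2-(trimethylsilyloxy)cyclohexa-1,3-dien-1-yl]-2-(trimethylsilyloxy)ethenyl}oxy)dimethylsilane | CC(C)=CCC/C(C)=C/COC1=CC(O[Si](C)(C)C)=C(CC1)/C(O[Si](C)(C)C)=C/O[Si](C)(C)C(C)(C)C | intermediate
8 | 3,4-dihydroxybenzaldehyde | O=Cc1ccc(O)c(O)c1 | starting material
9 | 3,4-bis[(tert-butyldimethylsilyl)oxy]benzaldehyde | O=Cc1ccc(O[Si](C)(C)C(C)(C)C)c(O[Si](C)(C)C(C)(C)C)c1 | intermediate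
10 | (2R,3R)-3-{3,4-bis[(tert-butyldimethylsilyl)oxy]phenyl}-2-[(tert-butyldimethylsilyl)oxy]-1-[4-(geranyloxy)-2-(trimethylsilyloxy)cyclohexa-1,3-dien-1-yl]-3-(trimethylsilyloxy)propan-1-one (anti aldol adduct) | CC(C)=CCC/C(C)=C/COC1=CC(O[Si](C)(C)C)=C(CC1)C(=O)[C@H](O[Si](C)(C)C(C)(C)C)[C@@H](c1ccc(O[Si](C)(C)C(C)(C)C)c(O[Si](C)(C)C(C)(C)C)c1)O[Si](C)(C)C | intermediate
11 | (2R,3R)-2-{3,4-bis[(tert-butyldimethylsilyl)oxy]phenyl}-3-[(tert-butyldimethylsilyl)oxy]-7-(geranyloxy)-2,3,5,6-tetrahydro-4H-chromen-4-one (2,3-trans) | CC(C)=CCC/C(C)=C/COC1=CC2=C(CC1)C(=O)[C@H](O[Si](C)(C)C(C)(C)C)[C@@H](c1ccc(O[Si](C)(C)C(C)(C)C)c(O[Si](C)(C)C(C)(C)C)c1)O2 | intermediate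
12 | (2R,3R)-2-{3,4-bis[(tert-butyldimethylsilyl)oxy]phenyl}-3-[(tert-butyldimethylsilyl)oxy]-7-(geranyloxy)-2,3-dihydro-4H-chromen-4-one | CC(C)=CCC/C(C)=C/COc1ccc2c(c1)O[C@H](c1ccc(O[Si](C)(C)C(C)(C)C)c(O[Si](C)(C)C(C)(C)C)c1)[C@@H](O[Si](C)(C)C(C)(C)C)C2=O | intermediate
13 | (2R,3R)-2-(3,4-dihydroxyphenyl)-7-(geranyloxy)-3-hydroxy-2,3-dihydro-4H-chromen-4-one | CC(C)=CCC/C(C)=C/COc1ccc2c(c1)O[C@H](c1ccc(O)c(O)c1)[C@@H](O)C2=O | target

**Step count and risks**

Total step count: 7. Longest linear sequence: 6 steps (1, 2, 3, 5, 6, 7).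

Steps most likely to fail:

1. Step 5. The process that may fail is facial discrimination at the aldehyde by the titanium–BINOL complex with this hindered α-silyloxy triene, so that C2 would form with low enantiomeric purity. The fallback sets out from 7 and 9 and comes back at 11. The same two bonds are made without asymmetric induction by BF3·OEt2 (1 equiv) in CH2Cl2 at −78 °C followed by CF3CO2H, an open-transition-state Mukaiyama cyclocondensation that should be trans-selective. It passes through the racemic aldol silyl ether (10 together with its enantiomer, ent-aldol silyl ether F1) to the racemic trans product (11 together with its (2S,3S)-enantiomer, ent-tetrahydrochromenone F2). Compound 11 is then separated from F2 by preparative HPLC on an amylose tris(3,5-dimethylphenylcarbamate) chiral stationary phase and enters step 6.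

2. Step 3. The process that may fail is regioselective deprotonation, with LDA attacking C6 of the ring (the vinylogous γ-position) in competition with C3, or hydrolytic loss of the trimethylsilyl enol ethers during handling. The fallback sets out from 5 and comes back at 11. Thermodynamic soft enolization without strong base (TBSOTf 2.5 equiv, Et3N, CH2Cl2, −78 → 0 °C) should give the bis(tert-butyldimethylsilyl) triene F3, which should tolerate chromatography on Et3N-deactivated silica. F3 takes the place of 7 in step 5 (same titanium–BINOL catalyst at higher loading), passes through the aldol tert-butyldimethylsilyl ether F4 and closes to 11 on acid treatment.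

3. Step 2. The process that may fail is C-acylation, through proton transfer between the enolate and the amide or slow addition to the Weinreb amide, returning 3. The fallback sets out from 3 and comes back at 5. The same lithium enolate is added at −78 °C to commercial (tert-butyldimethylsilyloxy)acetaldehyde (aldol addition) to give the β-hydroxy ketone F5 as a diastereomer mixture. Dess–Martin periodinane (NaHCO3, CH2Cl2, rt) then oxidizes F5 to 5.

**Further compounds**

F1 | step 5 | ent-aldol silyl ether, the (2S,3S)-enantiomer of 10 | CC(C)=CCC/C(C)=C/COC1=CC(O[Si](C)(C)C)=C(CC1)C(=O)[C@@H](O[Si](C)(C)C(C)(C)C)[C@H](c1ccc(O[Si](C)(C)C(C)(C)C)c(O[Si](C)(C)C(C)(C)C)c1)O[Si](C)(C)C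
F2 | step 5 | ent-tetrahydrochromenone, the (2S,3S)-enantiomer of 11 | CC(C)=CCC/C(C)=C/COC1=CC2=C(CC1)C(=O)[C@@H](O[Si](C)(C)C(C)(C)C)[C@H](c1ccc(O[Si](C)(C)C(C)(C)C)c(O[Si](C)(C)C(C)(C)C)c1)O2
F3 | step 3 | bis(tert-butyldimethylsilyl) triene, the analogue of 7 with both enol oxygens carrying tert-butyldimethylsilyl | CC(C)=CCC/C(C)=C/COC1=CC(O[Si](C)(C)C(C)(C)C)=C(CC1)/C(O[Si](C)(C)C(C)(C)C)=C/O[Si](C)(C)C(C)(C)C
F4 | step 3 | aldol tert-butyldimethylsilyl ether, the (2R,3R) analogue of 10 with tert-butyldimethylsilyl on the C2 and C8a oxygens | CC(C)=CCC/C(C)=C/COC1=CC(O[Si](C)(C)C(C)(C)C)=C(CC1)C(=O)[C@H](O[Si](C)(C)C(C)(C)C)[C@@H](c1ccc(O[Si](C)(C)C(C)(C)C)c(O[Si](C)(C)C(C)(C)C)c1)O[Si](C)(C)C(C)(C)C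
F5 | step 2 | 6-{2-[(tert-butyldimethylsilyl)oxy]-1-hydroxyethyl}-3-(geranyloxy)cyclohex-2-en-1-one (diastereomer mixture) | CC(C)=CCC/C(C)=C/COC1=CC(=O)C(CC1)C(O)CO[Si](C)(C)C(C)(C)C
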